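# Proposed total synthesis of 3-[4-(1H-indol-3-yl)-2,3,5,6-tetramethoxyphenyl]-5-prenyl-1H-indole (24) by ring expansion of a squarate-derived cyclobutenone

## The problem

Compound 24 is a hexasubstituted benzene. Two indol-3-yl groups stand para to each other on C1 and C4 of the central ring, the other four carbons (C2, C3, C5, C6) carry methoxy groups, and the indoles differ only by the prenyl group at C5 of indole A (the indole on C1). The molecule has no stereocentre, so the task is purely regiochemical: the sequence aryl/OMe/OMe/aryl/OMe/OMe has to be laid down, and two nearly identical indoles have to be delivered once each to defined positions. Each biaryl bond is flanked by two ortho methoxy groups on one side and by C2–H and C4–H of the indole on the other, so cross-coupling onto a finished tetraoxygenated ring would be slow and, with two like partners, statistical. The groups that will not stand rough treatment are the prenyl double bond (protic and Lewis acids add across it or cyclise it onto the benzo ring; electrophilic halogen attacks it), the free indoles (acid, oxidants, electrophiles at C2) and the electron-rich core, which at the hydroquinone stage is oxidised by air to the quinone. The feature that opens the structure is the substitution pattern: C2–C3–C4–C5 carry O, OMe, indole B and O, which is a squarate four-carbon unit with one alkoxy group exchanged for an aryl group, while C1–C6 carries indole A and OMe, which is a 1-aryl-2-methoxyvinyl group. Joining that vinyl group to the squarate-derived cyclobutenone leaves only the C5–C6 bond to be made, and a thermal ring expansion makes it.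

## Retrosynthesis

**24 from 23.** The last bonds cut are the N–S bond on indole B and the N–CH2 bond of the SEM group on indole A. The two nitrogens carry different groups because the fragments have different duties (see below), but both groups fall to fluoride, so 23 needs one operation. Nothing else in 23 is sensitive to fluoride or base.

**23 from 22.** The O–CH3 bonds on C2 and C5 are cut, giving hydroquinone 22. This is preferred to any plan that brings in all four methoxy groups on a preformed benzene, because the two hydroxyls of 22 are exactly what the ring-forming step delivers. The forward reaction must methylate two hindered phenols without letting the dianion be oxidised.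

**22 from 19.** The C5–C6 bond is cut and C2 is reconnected to C5, which turns the benzene ring into the cyclobutenone (±)-19 (forward: through ketene 20 and dienone 21). The neighbouring options are a twofold cross-coupling on a tetraoxygenated benzene core or stepwise arylation of a quinone. Both have to form the two hindered aryl bonds and tell two like indoles apart; in 19 both indoles already sit on sp2 carbons. The precursor has no benzene ring and is assembled from two fragments by one C–C bond. The forward step needs outward rotation of the hydroxyl on ring opening and a 6π closure onto the methoxyvinyl terminus.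

**19 from 18 and 8.** The bond between the carbinol carbon and the vinyl carbon is cut, giving vinyllithium 18 and cyclobutenedione 8. The addition must go to the carbonyl next to the methoxy-bearing carbon. The other carbonyl is a vinylogous ester and is shielded by the indolyl group. The carbonyl to be attacked is conjugated with indole B, and an electron-rich indol-3-yl group would deactivate it as a vinylogous amide; for that reason indole B carries a phenylsulfonyl group, which turns its donor strength down. The reagent 18 is taken from stannane 17 by tin–lithium exchange at −78 °C. A cis-2-alkoxyvinyllithium is stable at that temperature, whereas routes that need warming (decomposition of a sulfonylhydrazone dianion) risk loss of LiOMe.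

**17 from 16 from 14.** The C–Sn bond is traced to the C–O bond of enol triflate 16 and that to ketone 14. The enolate of an α-alkoxy aryl ketone has O− and OMe cis, so triflate, tin and finally lithium all end up cis to the methoxy group, which is the arrangement in which anti elimination is impossible. The precursor is a plain ketone with one enolisable position.

**14 from 12 and 13; 12 from 11; 11 from 9 and 10.** The C5–prenyl bond is cut (Stille coupling of bromide 12 with stannane 13), then the N–SEM bond, then the C3–acyl bond (acylation of 9 with 10). The order keeps the Lewis acid of the acylation away from the alkene and uses the bromine of commercial 9 as the handle. SEM is chosen for indole A because it survives amide base and organolithium and, unlike a sulfonyl group, does not acidify C2–H next to the carbanion of 18.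

**8 from 3 and 4; 3 from 1.** The bond from C3 of indole B to the four-membered ring is cut, giving the 3-lithioindole 5 (from iodide 3) and dimethyl squarate 4; the adduct 6 is transposed through trifluoroacetate 7. Iodide 3 comes from indole 1 by iodination and N-sulfonylation. The forward reaction must trap 5 before lithium migrates to C2, hence the very low temperature.

## Roads not taken

**Alternative 1:** Fischer indolisation to build indole A last. The cut is through the pyrrole ring of indole A (C3–C3a and N1–C2). Forward, [4-prenylphenyl]hydrazine A2 condenses with the arylacetaldehyde A3; under protic acid the ene-hydrazine rearranges and loses ammonia to give A1.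
- Merits: a para-substituted hydrazine can give only the 5-prenyl indole, so the prenyl position is fixed without any allyl cross-coupling, and indole A never needs a protecting group. In this respect it is cleaner than the chosen plan, whose Stille coupling has to rely on reductive elimination at the unhindered allyl terminus.
- Weak points: A3 already contains the hexasubstituted ring and the hindered bond to indole B, so the hard part is presupposed. The acetaldehyde chain sits between two methoxy groups, which hinders both its installation and the sigmatropic step. The prenyl alkene must survive warm acid, and A2 is oxidation-sensitive.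
- Comparison: the chosen plan sets against the cleaner prenyl placement that it creates the central ring and places both indoles in one neutral thermal step, and that the prenyl group never meets acid.

**Alternative 2:** Head-to-tail condensation of two indolylpyruvate thioesters. The cut is at C1–C2 and C4–C5 of the central ring. Forward, thioesters A5 and A6 (taken here as S-ethyl) acylate each other under soft enolisation to give dihydroxyquinone A4, which O-methylation and reductive methylation would carry to the target.
- Merits: this is the shortest route, needs no protecting groups, has both indolyl–ring bonds preformed and reaches the quinone oxidation level directly. In step count and protecting-group economy it is better than the chosen plan.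
- Weak points: A5 and A6 differ only in a remote prenyl group and so react alike. Crossed and self-condensation compete statistically, the symmetrical quinones A7 and A8 form beside A4, and at best half the material can be A4. The α-keto thioesters are enol-rich and can also undergo aldol or head-to-head reactions. Free indoles are exposed to a quinone oxidant.
- Comparison: the chosen plan sets against the shorter route a non-statistical placement of each indole, paid for with organometallic steps and two protecting groups.

**Alternative 3:** Benzyne annulation of a 2H-azirine to build indole B. The cut is at N1–C7a and C3–C3a of indole B. Forward, benzyne released from A11 by fluoride (CsF) is attacked by the nitrogen of azirine A10, the aryl anion closes on the imine carbon and the strained N–C bond opens to give A9.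
- Merits: indole B is unsubstituted, so nothing has to be differentiated. The conditions are nearly neutral and leave prenyl and SEM alone, and the free N–H is obtained directly. The key step is milder than the low-temperature organolithium steps of the chosen plan.
- Weak points: A10 carries the whole hexasubstituted ring and indole A, so the core is again presupposed. The azirine must be made on a carbon flanked by two methoxy groups. Benzyne is unselective and can N-arylate A9, undergo an ene reaction with the prenyl group or attack the electron-rich rings.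
- Comparison: the chosen plan sets against the milder key step that it solves the central ring directly and in fewer steps.

Key step: step 9

## Route

Abbreviations in names: SEM = [2-(trimethylsilyl)ethoxy]methyl on N1 of indole A; prenyl = 3-methylbut-2-en-1-yl.

Remark on the chemistry: the (Z) geometry drawn for 15–19 assumes the usual enolate of an α-alkoxy aryl ketone with O− and OMe cis; it is erased in step 9 and matters only for the lifetime of 18.

Step 1
Reactants: 1 indole
Product: 3 3-iodo-1-(phenylsulfonyl)indole, via 3-iodoindole 2 (not isolated)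
Conditions: I2, KOH, DMF, rt; then NaH, PhSO2Cl, 0 °C to rt (one pot)
Reagents that add atoms: iodine, [I][I]; benzenesulfonyl chloride, O=S(=O)(Cl)c1ccccc1
Why: Electrophilic iodination at C3 followed by N-sulfonylation of the indolide in the same flask, so the labile 3-iodoindole is never handled; phenylsulfonyl (no benzylic hydrogens) tolerates the halogen–lithium exchange of step 2 and later lowers the donor strength of indole B.

Step 2
Reactants: 3 3-iodo-1-(phenylsulfonyl)indole; 4 dimethyl squarate
Product: 8 3-methoxy-4-[1-(phenylsulfonyl)indol-3-yl]cyclobut-3-ene-1,2-dione, via 3-lithio-1-(phenylsulfonyl)indole 5 (not isolated), via lithium alkoxide of the squarate 1,2-adduct 6 (not isolated), via trifluoroacetate of the squarate 1,2-adduct 7 (not isolated)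
Conditions: t-BuLi (2 equiv), THF, −100 °C; cannulate into 4, THF, −100 to −78 °C; (CF3CO)2O, −78 °C; aq. NH4Cl, rt
Reagents that add atoms: water, O
Why: Iodine–lithium exchange at −100 °C gives the 3-lithioindole before it can isomerise to the 2-lithio species; 1,2-addition to one squarate carbonyl, O-trifluoroacetylation and hydrolytic loss of trifluoroacetate and methanol through the methoxy-stabilised cyclobutenyl cation transpose the carbonyl, the standard route from a dialkyl squarate to a 3-aryl-4-alkoxycyclobutenedione.

Step 3
Reactants: 9 5-bromoindole; 10 methoxyacetyl chloride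
Product: 11 1-(5-bromo-1H-indol-3-yl)-2-methoxyethan-1-one
Conditions: Et2AlCl (1.5 equiv), CH2Cl2, 0 °C; then 10, 0 °C
Reagents that add atoms: none
Why: Friedel–Crafts C3-acylation of an unprotected indole through its N-aluminium derivative; Et2AlCl consumes the HCl and the acid chloride is attacked without a free acylium ion, so loss of CO from the α-alkoxyacyl unit is not expected, and no alkene is yet present to meet the Lewis acid.

Step 4
Reactants: 11 1-(5-bromo-1H-indol-3-yl)-2-methoxyethan-1-one
Product: 12 1-(5-bromo-1-SEM-indol-3-yl)-2-methoxyethan-1-one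
Conditions: NaH (1.1 equiv), DMF, 0 °C; SEMCl, 0 °C to rt
Reagents that add atoms: 2-(trimethylsilyl)ethoxymethyl chloride, C[Si](C)(C)CCOCCl
Why: N-alkylation of the indolide; the N–H of a 3-acylindole is far more acidic than the CH2OMe group, so one equivalent of base gives the nitrogen anion only.

Step 5
Reactants: 12 1-(5-bromo-1-SEM-indol-3-yl)-2-methoxyethan-1-one; 13 tributyl(3-methylbut-2-en-1-yl)stannane
Product: 14 2-methoxy-1-(5-prenyl-1-SEM-indol-3-yl)ethan-1-one
Conditions: Pd(PPh3)4 (5 mol %), DMF, 100 °C
Reagents that add atoms: none
Why: Stille coupling; zerovalent palladium inserts into the C5–Br bond, the allyl group is transferred from tin and the aryl(π-prenyl) complex of divalent palladium eliminates reductively at the unsubstituted CH2 terminus to give the linear prenyl arene; the neutral conditions leave ketone and SEM group untouched.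

Step 6
Reactants: 14 2-methoxy-1-(5-prenyl-1-SEM-indol-3-yl)ethan-1-one
Product: 16 (Z)-2-methoxy-1-(5-prenyl-1-SEM-indol-3-yl)ethenyl trifluoromethanesulfonate, via potassium (Z)-enolate 15 (not isolated)
Conditions: KN(SiMe3)2, THF, −78 °C; PhNTf2, −78 to 0 °C; Et3N-buffered work-up
Reagents that add atoms: N-phenylbis(trifluoromethanesulfonimide), O=S(=O)(N(c1ccccc1)S(=O)(=O)C(F)(F)F)C(F)(F)F
Why: Enolate O-sulfonylation; the only enolisable position is the CH2OMe group and the enolate has O− and OMe cis, so the triflate oxygen and the methoxy group end up cis, the geometry later needed for a stable vinyllithium.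

Step 7
Reactants: 16 (Z)-2-methoxy-1-(5-prenyl-1-SEM-indol-3-yl)ethenyl trifluoromethanesulfonate
Product: 17 3-[(Z)-2-methoxy-1-(trimethylstannyl)ethenyl]-5-prenyl-1-SEM-indole
Conditions: Me3SnSnMe3, Pd(PPh3)4 (5 mol %), LiCl, THF, 65 °C; neutral alumina
Reagents that add atoms: hexamethylditin, C[Sn](C)(C)[Sn](C)(C)C
Why: Palladium-catalysed stannylation of an enol triflate with a distannane (oxidative addition, tin-to-palladium transmetalation, reductive elimination) proceeds with retention of alkene geometry, so tin stays cis to the methoxy group; acid is avoided because the product protodestannylates easily.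

Step 8
Reactants: 17 3-[(Z)-2-methoxy-1-(trimethylstannyl)ethenyl]-5-prenyl-1-SEM-indole; 8 3-methoxy-4-[1-(phenylsulfonyl)indol-3-yl]cyclobut-3-ene-1,2-dione
Product: 19 (±)-4-hydroxy-3-methoxy-4-[(Z)-2-methoxy-1-(5-prenyl-1-SEM-indol-3-yl)ethenyl]-2-[1-(phenylsulfonyl)indol-3-yl]cyclobut-2-en-1-one, via cis-2-methoxyvinyllithium 18 (not isolated)
Conditions: MeLi (1 equiv), THF, −78 °C; cannulate into 8, THF, −78 °C; aq. NH4Cl, −78 °C to rt; Et3N-deactivated silica
Reagents that add atoms: none
Why: Tin–lithium exchange at −78 °C gives 18 with retention, lithium being chelated by the cis methoxy group and unable to eliminate anti, as in cis-2-alkoxyvinyllithium reagents; 1,2-addition goes to the carbonyl next to the methoxy-bearing carbon because the other carbonyl is a vinylogous ester shielded by the indolyl group and the sulfonyl group keeps indole B from deactivating the carbonyl under attack; the carbinol centre forms racemic and is destroyed in step 9, and acid is excluded because a 2-methoxyvinyl carbinol transposes to an enal.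

Step 9
Reactants: 19 (±)-4-hydroxy-3-methoxy-4-[(Z)-2-methoxy-1-(5-prenyl-1-SEM-indol-3-yl)ethenyl]-2-[1-(phenylsulfonyl)indol-3-yl]cyclobut-2-en-1-one
Product: 22 2,5-dimethoxy-3-(5-prenyl-1-SEM-indol-3-yl)-6-[1-(phenylsulfonyl)indol-3-yl]benzene-1,4-diol, via dienylketene 20 (not isolated), via cyclohexadienone 21 (not isolated)
Conditions: toluene (degassed), 110 °C, Ar; crude product kept under Ar
Reagents that add atoms: none
Why: Heating breaks the bond between the carbonyl carbon and the carbinol carbon in a conrotatory 4π electrocyclic opening; the hydroxyl, as the donor substituent, rotates outward, so the alkenyl group turns inward and lies cis to the ketene in dienylketene 20. Disrotatory 6π electrocyclisation of 20 then joins the ketene carbon to the methoxy-bearing vinyl carbon (the C5–C6 bond of the central ring), closing the six-membered carbocycle as dienone 21, and enolisation gives the aromatic hydroquinone 22. The closest known reaction type is the thermal rearrangement of squarate-derived 4-alkenyl-4-hydroxycyclobutenones to hydroquinones (Moore-type ring expansion). No stereocentre is formed: the carbinol centre and the alkene geometry of 19 are both erased on aromatisation. The selectivity needed is torquoselectivity, secured by the strong preference of an oxygen donor on the sp3 carbon for outward rotation; inward rotation would let the hydroxyl capture the ketene as a butenolide. Closure can only occur onto the vinyl terminus, since attack on C2 of indole A would give a seven-membered ring, and the methoxy group on the inside of the triene terminus meets only the linear, unhindered ketene carbon. The para relation of the indoles and the placing of the hydroxyls on C2 and C5 are inherited from the regiochemistry of step 8; oxygen is excluded because 22 is easily oxidised to the quinone.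

Step 10
Reactants: 22 2,5-dimethoxy-3-(5-prenyl-1-SEM-indol-3-yl)-6-[1-(phenylsulfonyl)indol-3-yl]benzene-1,4-diol
Product: 23 3-{2,3,5,6-tetramethoxy-4-[1-(phenylsulfonyl)indol-3-yl]phenyl}-5-prenyl-1-SEM-indole
Conditions: Me2SO4, K2CO3, acetone, reflux, Ar
Reagents that add atoms: dimethyl sulfate, COS(=O)(=O)OC
Why: Williamson O-methylation of both phenols; exclusion of oxygen keeps the dianion from being oxidised to the quinone, and sulfonamide, SEM group and prenyl group are inert to carbonate in acetone.

Step 11
Reactants: 23 3-{2,3,5,6-tetramethoxy-4-[1-(phenylsulfonyl)indol-3-yl]phenyl}-5-prenyl-1-SEM-indole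
Product: 24 3-[4-(1H-indol-3-yl)-2,3,5,6-tetramethoxyphenyl]-5-prenyl-1H-indole
Conditions: Bu4NF (excess), H2NCH2CH2NH2, THF, reflux; aq. work-up
Reagents that add atoms: none
Why: Fluoride attacks silicon of the SEM group (ethene is expelled and the N-hydroxymethyl anion loses formaldehyde, which the diamine traps) and sulfur of the N-sulfonyl group; both indolide anions are protonated on work-up and nothing else in the molecule is sensitive to fluoride or base.

## Compound list

1 | indole (1H-indole) | c1ccc2[nH]ccc2c1 | starting material
2 | 3-iodo-1H-indole (formed in the flask, not isolated) | Ic1c[nH]c2ccccc12 | intermediate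
3 | 3-iodo-1-(phenylsulfonyl)-1H-indole | Ic1cn(S(=O)(=O)c2ccccc2)c2ccccc12 | intermediate
4 | dimethyl squarate (3,4-dimethoxycyclobut-3-ene-1,2-dione) | COC1=C(OC)C(=O)C1=O | starting material
5 | 3-lithio-1-(phenylsulfonyl)indole (not isolated) | [Li]c1cn(S(=O)(=O)c2ccccc2)c2ccccc12 | intermediate
6 | lithium (±)-2,3-dimethoxy-4-oxo-1-[1-(phenylsulfonyl)indol-3-yl]cyclobut-2-en-1-olate (not isolated) | [Li]OC1(c2cn(S(=O)(=O)c3ccccc3)c3ccccc23)C(OC)=C(OC)C1=O | intermediate
7 | (±)-2,3-dimethoxy-4-oxo-1-[1-(phenylsulfonyl)indol-3-yl]cyclobut-2-en-1-yl trifluoroacetate (not isolated) | O=C(OC1(c2cn(S(=O)(=O)c3ccccc3)c3ccccc23)C(OC)=C(OC)C1=O)C(F)(F)F | intermediate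
8 | 3-methoxy-4-[1-(phenylsulfonyl)-1H-indol-3-yl]cyclobut-3-ene-1,2-dione | COC1=C(c2cn(S(=O)(=O)c3ccccc3)c3ccccc23)C(=O)C1=O | intermediate
9 | 5-bromo-1H-indole | Brc1ccc2[nH]ccc2c1 | starting material
10 | methoxyacetyl chloride | COCC(Cl)=O | starting material
11 | 1-(5-bromo-1H-indol-3-yl)-2-methoxyethan-1-one | COCC(=O)c1c[nH]c2ccc(Br)cc12 | intermediate
12 | 1-(5-bromo-1-{[2-(trimethylsilyl)ethoxy]methyl}-1H-indol-3-yl)-2-methoxyethan-1-one | COCC(=O)c1cn(COCC[Si](C)(C)C)c2ccc(Br)cc12 | intermediate
13 | tributyl(3-methylbut-2-en-1-yl)stannane | CCCC[Sn](CCCC)(CCCC)CC=C(C)C | starting material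
14 | 2-methoxy-1-[5-(3-methylbut-2-en-1-yl)-1-{[2-(trimethylsilyl)ethoxy]methyl}-1H-indol-3-yl]ethan-1-one | COCC(=O)c1cn(COCC[Si](C)(C)C)c2ccc(CC=C(C)C)cc12 | intermediate
15 | potassium (Z)-2-methoxy-1-(5-prenyl-1-SEM-indol-3-yl)ethen-1-olate, O− cis to OMe (not isolated) | [K]O/C(=C\OC)c1cn(COCC[Si](C)(C)C)c2ccc(CC=C(C)C)cc12 | intermediate
16 | (Z)-2-methoxy-1-(5-prenyl-1-SEM-indol-3-yl)ethenyl trifluoromethanesulfonate, OTf cis to OMe | FC(F)(F)S(=O)(=O)O/C(=C\OC)c1cn(COCC[Si](C)(C)C)c2ccc(CC=C(C)C)cc12 | intermediate
17 | 3-[(Z)-2-methoxy-1-(trimethylstannyl)ethenyl]-5-prenyl-1-SEM-indole, Sn cis to OMe | C[Sn](C)(C)/C(=C\OC)c1cn(COCC[Si](C)(C)C)c2ccc(CC=C(C)C)cc12 | intermediate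
18 | [(E)-2-methoxy-1-(5-prenyl-1-SEM-indol-3-yl)ethenyl]lithium, Li cis to OMe (not isolated) | [Li]/C(=C\OC)c1cn(COCC[Si](C)(C)C)c2ccc(CC=C(C)C)cc12 | intermediate
19 | (±)-4-hydroxy-3-methoxy-4-[(Z)-2-methoxy-1-(5-prenyl-1-SEM-indol-3-yl)ethenyl]-2-[1-(phenylsulfonyl)indol-3-yl]cyclobut-2-en-1-one | O=C1C(c2cn(S(=O)(=O)c3ccccc3)c3ccccc23)=C(OC)C1(O)/C(=C\OC)c1cn(COCC[Si](C)(C)C)c2ccc(CC=C(C)C)cc12 | intermediate
20 | (3Z,5Z)-4-hydroxy-3,6-dimethoxy-5-(5-prenyl-1-SEM-indol-3-yl)-2-[1-(phenylsulfonyl)indol-3-yl]hexa-1,3,5-trien-1-one (dienylketene, not isolated) | O=C=C(c1cn(S(=O)(=O)c2ccccc2)c2ccccc12)/C(OC)=C(O)\C(=C/OC)c1cn(COCC[Si](C)(C)C)c2ccc(CC=C(C)C)cc12 | intermediate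
21 | (±)-4-hydroxy-3,6-dimethoxy-5-(5-prenyl-1-SEM-indol-3-yl)-2-[1-(phenylsulfonyl)indol-3-yl]cyclohexa-2,4-dien-1-one (not isolated) | O=C1C(c2cn(S(=O)(=O)c3ccccc3)c3ccccc23)=C(OC)C(O)=C(c2cn(COCC[Si](C)(C)C)c3ccc(CC=C(C)C)cc23)C1OC | intermediate
22 | 2,5-dimethoxy-3-(5-prenyl-1-SEM-indol-3-yl)-6-[1-(phenylsulfonyl)indol-3-yl]benzene-1,4-diol | Oc1c(-c2cn(S(=O)(=O)c3ccccc3)c3ccccc23)c(OC)c(O)c(-c2cn(COCC[Si](C)(C)C)c3ccc(CC=C(C)C)cc23)c1OC | intermediate
23 | 3-{2,3,5,6-tetramethoxy-4-[1-(phenylsulfonyl)-1H-indol-3-yl]phenyl}-5-(3-methylbut-2-en-1-yl)-1-{[2-(trimethylsilyl)ethoxy]methyl}-1H-indole | COc1c(-c2cn(S(=O)(=O)c3ccccc3)c3ccccc23)c(OC)c(OC)c(-c2cn(COCC[Si](C)(C)C)c3ccc(CC=C(C)C)cc23)c1OC | intermediate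
24 | 3-[4-(1H-indol-3-yl)-2,3,5,6-tetramethoxyphenyl]-5-(3-methylbut-2-en-1-yl)-1H-indole | COc1c(OC)c(-c2c[nH]c3ccc(CC=C(C)C)cc23)c(OC)c(OC)c1-c1c[nH]c2ccccc12 | target

## Step count and least certain steps

Total step count: 11. Longest linear sequence: 9 steps (steps 3 to 11, from 9); the other branch (steps 1 and 2) joins at step 8.

**Step 9 (key step).** The ring opening may occur with inward rotation of the hydroxyl, which would let the hydroxyl capture the ketene as a butenolide. The 6π closure may be slowed by the methoxy group on the inside of the triene terminus. The hydroquinone may be oxidised by adventitious oxygen during handling. Fallback: setting out from 17 and 8, the lithium alkoxide formed in step 8 is methylated in the flask with methyl triflate (−78 to 0 °C) instead of being protonated, which should give the methyl ether (±)-3,4-dimethoxy-4-[(Z)-2-methoxy-1-(5-prenyl-1-SEM-indol-3-yl)ethenyl]-2-[1-(phenylsulfonyl)indol-3-yl]cyclobut-2-en-1-one F1. It has no hydroxyl to trap the ketene. Thermolysis in toluene should then deliver the monophenol 2,4,5-trimethoxy-3-(5-prenyl-1-SEM-indol-3-yl)-6-[1-(phenylsulfonyl)indol-3-yl]phenol F2, which is not a hydroquinone and cannot pass to a quinone. Methylation as in step 10 brings it back to 23.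

**Step 8.** The carbanion 18 may decay before it meets the dione, by proton transfer from C2–H of either indole or by syn elimination of LiOMe; less likely, it may attack the vinylogous-ester carbonyl or the sulfonyl group. Fallback: setting out from 17, iododestannylation (I2, CH2Cl2, 0 °C) should give 3-[(Z)-1-iodo-2-methoxyethenyl]-5-prenyl-1-SEM-indole F3. Iodine–magnesium exchange with i-PrMgCl·LiCl (THF, −40 °C) then gives chloro[(Z)-2-methoxy-1-(5-prenyl-1-SEM-indol-3-yl)ethenyl]magnesium F4, which is less basic and much less prone to β-elimination than the lithium reagent. Its addition to 8 returns to 19.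

**Step 6.** The enol triflate may ionise or hydrolyse: the indol-3-yl group on the triflate-bearing carbon stabilises a vinyl cation and the enol ether is acid-labile, so material may be lost on work-up or chromatography. Fallback: setting out from 14, condensation with 2,4,6-triisopropylbenzenesulfonohydrazide (cat. HCl, THF, rt) gives N'-[2-methoxy-1-(5-prenyl-1-SEM-indol-3-yl)ethylidene]-2,4,6-triisopropylbenzenesulfonohydrazide F5. Two equivalents of n-BuLi (THF, −78 °C, brief warming until nitrogen evolution ends, recooling) generate 18 by Shapiro reaction, and addition to 8 returns to 19, bypassing 16 and 17. The price is the warming period, which 18 must survive.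

**Step 2.** Lithium may migrate from C3 to C2 of the sulfonylindole if the temperature rises before the squarate is reached, giving the 2-substituted isomer, and a second aryllithium may add to adduct 6. Fallback: setting out from 1, uncatalysed Friedel–Crafts reaction of indole with squaric acid dichloride (3,4-dichlorocyclobut-3-ene-1,2-dione; Et2O, 0 °C to rt) gives 3-chloro-4-(1H-indol-3-yl)cyclobut-3-ene-1,2-dione F6. Methanolysis gives 3-(1H-indol-3-yl)-4-methoxycyclobut-3-ene-1,2-dione F7, and N-sulfonylation (PhSO2Cl, Et3N, cat. DMAP, CH2Cl2) returns to 8 without any lithioindole.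

**Step 5.** Allylic transposition during transmetalation or reductive elimination may give the 1,1-dimethylallyl isomer, and the double bond may migrate into conjugation with the ring at 100 °C. Fallback: setting out from 12, the polarity is reversed. Miyaura borylation (B2pin2, KOAc, PdCl2(dppf), dioxane, 80 °C) gives 2-methoxy-1-[5-(4,4,5,5-tetramethyl-1,3,2-dioxaborolan-2-yl)-1-SEM-indol-3-yl]ethan-1-one F8. Suzuki–Miyaura coupling with prenyl bromide (Pd(PPh3)4, K2CO3, THF/H2O, 60 °C) returns to 14; here the π-prenyl complex of divalent palladium comes from the electrophile and couples at its unhindered CH2 end.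

## Further compounds

F1 | step 9 | (±)-3,4-dimethoxy-4-[(Z)-2-methoxy-1-(5-prenyl-1-SEM-indol-3-yl)ethenyl]-2-[1-(phenylsulfonyl)indol-3-yl]cyclobut-2-en-1-one | O=C1C(c2cn(S(=O)(=O)c3ccccc3)c3ccccc23)=C(OC)C1(OC)/C(=C\OC)c1cn(COCC[Si](C)(C)C)c2ccc(CC=C(C)C)cc12
F2 | step 9 | 2,4,5-trimethoxy-3-(5-prenyl-1-SEM-indol-3-yl)-6-[1-(phenylsulfonyl)indol-3-yl]phenol | Oc1c(-c2cn(S(=O)(=O)c3ccccc3)c3ccccc23)c(OC)c(OC)c(-c2cn(COCC[Si](C)(C)C)c3ccc(CC=C(C)C)cc23)c1OC
F3 | step 8 | 3-[(Z)-1-iodo-2-methoxyethenyl]-5-prenyl-1-SEM-indole | I/C(=C\OC)c1cn(COCC[Si](C)(C)C)c2ccc(CC=C(C)C)cc12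
F4 | step 8 | chloro[(Z)-2-methoxy-1-(5-prenyl-1-SEM-indol-3-yl)ethenyl]magnesium (Mg cis to OMe) | Cl[Mg]/C(=C\OC)c1cn(COCC[Si](C)(C)C)c2ccc(CC=C(C)C)cc12
F5 | step 6 | N'-[2-methoxy-1-(5-prenyl-1-SEM-indol-3-yl)ethylidene]-2,4,6-triisopropylbenzenesulfonohydrazide | COCC(=NNS(=O)(=O)c1c(C(C)C)cc(C(C)C)cc1C(C)C)c1cn(COCC[Si](C)(C)C)c2ccc(CC=C(C)C)cc12
F6 | step 2 | 3-chloro-4-(1H-indol-3-yl)cyclobut-3-ene-1,2-dione | ClC1=C(c2c[nH]c3ccccc23)C(=O)C1=O
F7 | step 2 | 3-(1H-indol-3-yl)-4-methoxycyclobut-3-ene-1,2-dione | COC1=C(c2c[nH]c3ccccc23)C(=O)C1=O
F8 | step 5 | 2-methoxy-1-[5-(4,4,5,5-tetramethyl-1,3,2-dioxaborolan-2-yl)-1-SEM-indol-3-yl]ethan-1-one | COCC(=O)c1cn(COCC[Si](C)(C)C)c2ccc(B3OC(C)(C)C(C)(C)O3)cc12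
A1 | alternative 1 | 3-[2,3,5,6-tetramethoxy-4-(1-tosylindol-3-yl)phenyl]-5-prenyl-1H-indole | COc1c(OC)c(-c2c[nH]c3ccc(CC=C(C)C)cc23)c(OC)c(OC)c1-c1cn(S(=O)(=O)c2ccc(C)cc2)c2ccccc12
A2 | alternative 1 | [4-(3-methylbut-2-en-1-yl)phenyl]hydrazine | NNc1ccc(CC=C(C)C)cc1
A3 | alternative 1 | 2-[2,3,5,6-tetramethoxy-4-(1-tosyl-1H-indol-3-yl)phenyl]acetaldehyde | O=CCc1c(OC)c(OC)c(-c2cn(S(=O)(=O)c3ccc(C)cc3)c3ccccc23)c(OC)c1OC
A4 | alternative 2 | 2,5-dihydroxy-3-(1H-indol-3-yl)-6-(5-prenyl-1H-indol-3-yl)-1,4-benzoquinone | O=C1C(O)=C(c2c[nH]c3ccccc23)C(=O)C(O)=C1c1c[nH]c2ccc(CC=C(C)C)cc12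
A5 | alternative 2 | S-ethyl 3-(1H-indol-3-yl)-2-oxopropanethioate | CCSC(=O)C(=O)Cc1c[nH]c2ccccc12
A6 | alternative 2 | S-ethyl 3-(5-prenyl-1H-indol-3-yl)-2-oxopropanethioate | CCSC(=O)C(=O)Cc1c[nH]c2ccc(CC=C(C)C)cc12
A7 | alternative 2 | 2,5-dihydroxy-3,6-bis(1H-indol-3-yl)-1,4-benzoquinone | O=C1C(O)=C(c2c[nH]c3ccccc23)C(=O)C(O)=C1c1c[nH]c2ccccc12
A8 | alternative 2 | 2,5-dihydroxy-3,6-bis(5-prenyl-1H-indol-3-yl)-1,4-benzoquinone | O=C1C(O)=C(c2c[nH]c3ccc(CC=C(C)C)cc23)C(=O)C(O)=C1c1c[nH]c2ccc(CC=C(C)C)cc12
A9 | alternative 3 | 3-[4-(1H-indol-3-yl)-2,3,5,6-tetramethoxyphenyl]-5-prenyl-1-SEM-indole | COc1c(OC)c(-c2c[nH]c3ccccc23)c(OC)c(OC)c1-c1cn(COCC[Si](C)(C)C)c2ccc(CC=C(C)C)cc12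
A10 | alternative 3 | 3-[2,3,5,6-tetramethoxy-4-(5-prenyl-1-SEM-indol-3-yl)phenyl]-2H-azirine | COc1c(OC)c(C2=NC2)c(OC)c(OC)c1-c1cn(COCC[Si](C)(C)C)c2ccc(CC=C(C)C)cc12
A11 | alternative 3 | 2-(trimethylsilyl)phenyl trifluoromethanesulfonate | C[Si](C)(C)c1ccccc1OS(=O)(=O)C(F)(F)F
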